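**Retrosynthetic overview** (C7 = benzylic carbon, C8 = stereocentre, C9 = methyl)
- The C7 methylene comes from a C7 carbonyl (hydride reduction, then ionic hydrogenation). The free phenol comes from a PMB ether that is lost in the same acid. The precursor is therefore an (S)-alpha-aryloxy aryl ketone.
- The C8–OAr bond comes from Mitsunobu inversion of an (R)-alpha-hydroxy ketone with 4-allyl-2,6-dimethoxyphenol.
- The key C7–C8 bond comes from an enantioselective cross-benzoin. The formyl carbon of O-PMB-vanillin acts as an acyl anion (Breslow intermediate on thiamine diphosphate in benzaldehyde lyase) and attacks the carbonyl carbon of acetaldehyde. C8 is created as (R) in this C–C bond-forming event.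
- No ring is formed. Both benzene rings are bought intact (vanillin and 4-allyl-2,6-dimethoxyphenol).

Assumption: the stereocentre in the given SMILES is (S) by CIP analysis, and recombinant benzaldehyde lyase counts as an obtainable catalyst.

**Step 1**
Reactants: 1 vanillin
Product: 2 3-methoxy-4-[(4-methoxybenzyl)oxy]benzaldehyde (O-PMB-vanillin)
Conditions: PMBCl (1.1 equiv), K2CO3 (1.5 equiv), DMF, 60 °C, 4 h
Reagents that add atoms: 4-methoxybenzyl chloride, COc1ccc(CCl)cc1
Why: Williamson ether synthesis, in which the acidic vanillin phenoxide is alkylated cleanly by the benzylic chloride to give a PMB ether that is inert to buffer, Mitsunobu reagents and NaBH4 but falls off in the acid of step 4; no stereocentre is involved.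

**Step 2** (key step)
Reactants: 2 O-PMB-vanillin; 3 acetaldehyde
Product: 5 (R)-2-hydroxy-1-{3-methoxy-4-[(4-methoxybenzyl)oxy]phenyl}propan-1-one, via ThDP-bound Breslow enaminol 4 (not isolated)
Conditions: MeCHO (10 equiv, in portions), benzaldehyde lyase (BAL, Pseudomonas fluorescens, recombinant), thiamine diphosphate (0.25 mM), MgSO4 (2.5 mM), K2HPO4/KH2PO4 buffer (50 mM, pH 7.5)/DMSO 7:3, 30 °C, 24–48 h
Reagents that add atoms: none
Why: Enzymatic asymmetric cross-benzoin (ThDP carboligation), in which the thiazolium ylide adds to the formyl group of 2 and proton transfer gives enaminol 4, an acyl anion equivalent whose formerly electrophilic carbon attacks the carbonyl carbon of acetaldehyde held in the small acceptor pocket with one face exposed, setting C8 as (R), as this lyase does for meta- and para-substituted benzaldehydes (aromatic aldehyde as donor, acetaldehyde as acceptor, ee above 98%).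

**Step 3**
Reactants: 5 (R)-hydroxy ketone; 6 4-allyl-2,6-dimethoxyphenol
Product: 8 (S)-2-(4-allyl-2,6-dimethoxyphenoxy)-1-{3-methoxy-4-[(4-methoxybenzyl)oxy]phenyl}propan-1-one, via alkoxyphosphonium ion 7 (not isolated)
Conditions: 6 (1.3 equiv), PPh3 (1.5 equiv), DIAD (1.5 equiv), toluene, 0 °C to rt, 12 h
Reagents that add atoms: none
Why: Mitsunobu reaction, in which PPh3/DIAD turn the carbinol into 7 and the phenoxide of 6 (pKa about 10) displaces Ph3PO from the carbonyl-activated secondary carbon by SN2 with inversion, converting (R)-C8 into (S)-C8 in an essentially neutral medium that does not enolise the ketone, while the PMB ether keeps the more acidic para-acylphenol out of the reaction.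

**Step 4**
Reactants: 8 (S)-aryloxy ketone
Product: 11 (S)-4-[2-(4-allyl-2,6-dimethoxyphenoxy)propyl]-2-methoxyphenol (target CNP0225369.1), via benzylic alcohol 9 (not isolated), via PMB ether of the target 10 (not isolated)
Conditions: NaBH4 (0.6 equiv), THF/MeOH 1:1, 0 °C to rt, 1 h; evaporate; then Et3SiH (6 equiv), TFA/CH2Cl2 1:4, −20 °C to rt, 2 h (same flask); aq NaHCO3
Reagents that add atoms: none
Why: Carbonyl reduction followed by ionic hydrogenation (Kursanov–Parnes), in which NaBH4 removes the enolisable ketone within minutes, the para-alkoxybenzylic alcohol 9 ionises in dilute TFA and takes hydride from Et3SiH to give 10, and the same acid cleaves the PMB ether while Et3SiH reduces the 4-methoxybenzyl cation, leaving the monosubstituted allyl alkene, the methyl ethers and the secondary alkyl aryl ether untouched and breaking no bond at C8, so (S) is retained.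

**Compound list**
1 | vanillin | COc1cc(C=O)ccc1O | starting material
2 | 3-methoxy-4-[(4-methoxybenzyl)oxy]benzaldehyde | COc1ccc(COc2ccc(C=O)cc2OC)cc1 | intermediate
3 | acetaldehyde | CC=O | starting material
4 | ThDP-bound Breslow enaminol of 2 (2-[aryl(hydroxy)methylidene]thiazoline form of thiamine diphosphate, acyl anion equivalent) | Cc1ncc(CN2C(C)=C(CCOP(=O)(O)OP(=O)(O)O)SC2=C(O)c2ccc(OCc3ccc(OC)cc3)c(OC)c2)c(N)n1 | intermediate
5 | (R)-2-hydroxy-1-{3-methoxy-4-[(4-methoxybenzyl)oxy]phenyl}propan-1-one | C[C@@H](O)C(=O)c1ccc(OCc2ccc(OC)cc2)c(OC)c1 | intermediate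
6 | 4-allyl-2,6-dimethoxyphenol | C=CCc1cc(OC)c(O)c(OC)c1 | starting material
7 | {[(R)-1-{3-methoxy-4-[(4-methoxybenzyl)oxy]phenyl}-1-oxopropan-2-yl]oxy}triphenylphosphonium ion | C[C@@H](O[P+](c1ccccc1)(c1ccccc1)c1ccccc1)C(=O)c1ccc(OCc2ccc(OC)cc2)c(OC)c1 | intermediate
8 | (S)-2-(4-allyl-2,6-dimethoxyphenoxy)-1-{3-methoxy-4-[(4-methoxybenzyl)oxy]phenyl}propan-1-one | C[C@H](Oc1c(OC)cc(CC=C)cc1OC)C(=O)c1ccc(OCc2ccc(OC)cc2)c(OC)c1 | intermediate
9 | (2S)-2-(4-allyl-2,6-dimethoxyphenoxy)-1-{3-methoxy-4-[(4-methoxybenzyl)oxy]phenyl}propan-1-ol (both C1 epimers) | C[C@H](Oc1c(OC)cc(CC=C)cc1OC)C(O)c1ccc(OCc2ccc(OC)cc2)c(OC)c1 | intermediate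
10 | (S)-5-allyl-1,3-dimethoxy-2-[(1-{3-methoxy-4-[(4-methoxybenzyl)oxy]phenyl}propan-2-yl)oxy]benzene | C[C@H](Oc1c(OC)cc(CC=C)cc1OC)Cc1ccc(OCc2ccc(OC)cc2)c(OC)c1 | intermediate
11 | (S)-4-[2-(4-allyl-2,6-dimethoxyphenoxy)propyl]-2-methoxyphenol | C=CCc1cc(OC)c(O[C@@H](C)Cc2ccc(O)c(OC)c2)c(OC)c1 | target

**Total step count:** 4 (step 4 is a two-stage sequence in one flask).
**Longest linear sequence:** 4 steps (1 → 2 → 5 → 8 → 11).

**Steps most likely to fail**

**Step 2.** The bulky, poorly soluble aldehyde 2 may be a poor donor for the lyase, and acetaldehyde can deactivate the enzyme. The fallback sets out from 2 and comes back at 5. It uses a stoichiometric acyl anion and sets C8 by reagent control.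
- Aldehyde 2 reacts with propane-1,3-dithiol and catalytic I2 (CH2Cl2, rt) to give the aryl dithiane F1.
- Deprotonation with n-BuLi (THF, −78 °C) and acylation with N-methoxy-N-methylacetamide gives the acetyl dithiane F2.
- Reduction with BH3·SMe2 and 10 mol% (S)-2-methyl-CBS-oxazaborolidine differentiates the quaternary dithianyl carbon from methyl and gives the (R)-carbinol F3.
- MeI/CaCO3 in aqueous MeCN unmasks the ketone to give 5.

**Step 3.** The flanked phenol 6 may react slowly, and the alpha-keto stereocentre could partly racemise. The fallback sets out from 5 and comes back at 8. It replaces the redox condensation with a preformed sulfonate electrophile.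
- Mesylation of 5 (MsCl, Et3N, CH2Cl2, −20 °C) gives the (R)-keto mesylate F4, which is isolated.
- Displacement by 6 with Cs2CO3 (1.0 equiv) in MeCN at 0 °C is a Williamson-type SN2 with inversion at the highly reactive alpha-keto carbon and gives 8.

**Step 4.** The C7 cation may lose H-8 to give an enol ether, which would racemise C8 or cleave the ether. The 4-methoxybenzyl cation may C-alkylate the electron-rich rings. The fallback sets out from 5 and comes back at 11. It removes the C7 oxygen before the aryl ether and the allyl group are present.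
- Hydrogenolysis of 5 (H2 3 bar, Pd/C, EtOH, cat. HCl) strips both the ketone oxygen and the PMB group and gives the (R)-phenol carbinol F5.
- Selective phenol silylation (TBSCl 1.0 equiv, imidazole, CH2Cl2, 0 °C) gives the (R)-silyl ether carbinol F6.
- Mitsunobu inversion with 6 (PPh3, DIAD, toluene) gives the (S)-silyl ether of the target F7.
- Bu4NF (THF, 0 °C) releases 11.

**Further compounds**
F1 | step 2 | 2-{3-methoxy-4-[(4-methoxybenzyl)oxy]phenyl}-1,3-dithiane | COc1ccc(COc2ccc(C3SCCCS3)cc2OC)cc1
F2 | step 2 | 1-(2-{3-methoxy-4-[(4-methoxybenzyl)oxy]phenyl}-1,3-dithian-2-yl)ethan-1-one | CC(=O)C1(SCCCS1)c1ccc(OCc2ccc(OC)cc2)c(OC)c1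
F3 | step 2 | (R)-1-(2-{3-methoxy-4-[(4-methoxybenzyl)oxy]phenyl}-1,3-dithian-2-yl)ethan-1-ol | C[C@@H](O)C1(SCCCS1)c1ccc(OCc2ccc(OC)cc2)c(OC)c1
F4 | step 3 | (R)-1-{3-methoxy-4-[(4-methoxybenzyl)oxy]phenyl}-1-oxopropan-2-yl methanesulfonate | C[C@@H](OS(C)(=O)=O)C(=O)c1ccc(OCc2ccc(OC)cc2)c(OC)c1
F5 | step 4 | (R)-4-(2-hydroxypropyl)-2-methoxyphenol | C[C@@H](O)Cc1ccc(O)c(OC)c1
F6 | step 4 | (R)-1-{4-[(tert-butyldimethylsilyl)oxy]-3-methoxyphenyl}propan-2-ol | C[C@@H](O)Cc1ccc(O[Si](C)(C)C(C)(C)C)c(OC)c1
F7 | step 4 | (S)-{4-[2-(4-allyl-2,6-dimethoxyphenoxy)propyl]-2-methoxyphenoxy}(tert-butyl)dimethylsilane | C[C@H](Oc1c(OC)cc(CC=C)cc1OC)Cc1ccc(O[Si](C)(C)C(C)(C)C)c(OC)c1
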